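**Assumption:** flavan numbering is used for each unit (O1, C2, C3, C4, C4a, C5–C8, C8a; ring A benzo, ring B 2-aryl, ring C pyran), "4β" means trans to the C3 oxygen of the same unit, and the structures of the key-step precursor and product were rechecked atom by atom against the target (4→8 connectivity, ring A substitution, configuration at C2, C3 and C4) and needed no correction.

## Structural features

The target is a prodelphinidin trimer: three 2,3-cis (2R,3R) flavan-3-ol units, each a chroman (rings A and C) with a pyrogallol ring B at C2, joined by two C4→C8 bonds. The upper unit is bonded only through C4, the central unit through both C4 and C8, and the lower unit only through C8; the single galloyl ester sits on the C3 oxygen of the central unit. Both interflavan bonds are 4β, so the upper and central units each carry three contiguous stereocentres (C2, C3, C4) and the lower unit two (C2, C3), eight in all. Fragile features are the eighteen free phenols (three pyrogallol rings and a gallate, sensitive to air and base), the acid-labile doubly benzylic interflavan bonds, the base-epimerisable C2 centres and the ester. The real difficulty is selectivity rather than ring construction: C8 against C6 on each phloroglucinol ring, the configuration at each C4, and the distinction of three C3 oxygens of which only one is acylated. The key step uses the fact that ring C of the lower unit is fused to a phloroglucinol ring whose C8 is already bonded to C4 of the central unit. A salicylaldehyde on that ring supplies O1, C8a, C4a and C4, and an enal supplies C2, C3 and ring B, so O1–C2 and C3–C4 are formed in one operation.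

## Logic of the disconnections

16 to 15: the eighteen phenolic O–CH2Ph bonds are cut last. Benzyl ethers tolerate Lewis acid, hydride, peracid and amine, and one neutral hydrogenolysis frees all phenols without touching the ester or the interflavan bonds. The demand is that every earlier step is compatible with benzyl ethers.

15 to 14 and 3: the C4(upper)–C8(central) bond is cut. The upper unit is an unmodified natural unit whose C4 can be made cationic, so a whole flavan and two of its stereocentres come from the chiral pool and only C4 is new. The forward step must favour C8 of the central unit over the C6 positions and over self-condensation of 3, and must give the 4β bond.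

14 to 13: the C3–H bond of the lower unit is cut, taking the carbinol back to a carbonyl. The stereochemical problem of the lower unit is thereby reduced to C2 alone. The forward reduction must deliver hydride anti to ring B, spare the ester and leave C2 untouched.

13 to 11 through 12: the C3 oxygen is traced back to a C3 formyl group; in the forward sense the C3–CHO bond is the one broken. The formyl group is needed for ring closure but is absent from the target, so a peracid oxygen insertion excises it. The forward step must oxidise one aldehyde among many electron-rich rings and cleave the formate without base strong enough to epimerise C2.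

11 to 8 and 10: O1–C2 and C3–C4 of the lower unit are cut. Both bonds adjoin the ring that already carries the central unit, and the cut divides the lower unit into a salicylaldehyde part and a three-carbon enal bearing ring B. One ring, two bonds and one stereocentre are gained in the forward step. The demand is a single free hydroxyl in 8 and catalyst control at C2.

10 to 9: the Cα=Cβ bond is cut, a two-carbon homologation of an aldehyde.

8 to 7: the aryl–CHO bond is cut. The phenol itself directs formylation to its only free ortho carbon, which requires that 7 has exactly one free phenol.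

7 to 5 and 6: the C4(central)–aryl bond is cut with the same polarity as a natural interflavan bond, a C4 cation and a phloroglucinol-type nucleophile. The forward step must attack ortho to the hydroxyl of 6 and on the β face.

5 to 3 and 4: the ester C–O bond at C3 of the central unit is cut. Acylating at this stage, before the other two C3 hydroxyls are present in the molecule, settles the differentiation of the three C3 oxygens. It also makes 3 a common intermediate for the central and the upper unit.

3 to 2 to 1: the C4–O bond (benzylic oxidation) and five O–benzyl bonds are cut, so all stereocentres of two of the three units come from 1.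

## Other disconnections considered

Alternative 1: The cut runs through C4–C4a of the upper unit and C4–C4a of the central unit. It traces the benzylated trimer A1 (free hydroxyl only at C3 of the central unit) to the open-chain bis(aryl ether) A2. In A2, C4 of the upper unit is a benzylic carbinol on C8 of the central ring A (either epimer would serve), and C3–C4 of the central unit is a trans-epoxide whose C4 carries an intact lower unit. In the forward step BF3·OEt2 would ionise both sites, and each cation would be captured by the ortho carbon of the aryloxy ring on its own C2 oxygen; the epoxide would open in the 6-endo sense with inversion to give the 3,4-trans arrangement.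
- In its favour: two rings and two C–C bonds form in one operation. The epoxide opening releases exactly the hydroxyl that must be galloylated, a differentiation equal to that of the chosen plan. No change of oxidation level is needed at any C3, which is better than the chosen plan's formyl-to-ketone-to-alcohol detour.
- Against it here: A2 holds five defined stereocentres, four in open-chain array, including two secondary benzylic aryl ether carbons on electron-rich rings that ionise easily. Each cation faces several nucleophilic arenes and oxygens, so cross-cyclisation and oligomerisation compete. The electron-rich aryl epoxide may ionise before the arene is aligned, losing the inversion, or rearrange to a ketone.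
- Comparison: on structure it builds two pyran rings where the chosen plan builds one and takes two complete units from the chiral pool. On mechanism, cation–arene capture onto a phloroglucinol ether is at least as dependable a bond formation as the addition of a hindered phenol to an iminium ion, but its choice among competing nucleophiles is less secure. On step economy it is better after the key step (acylation with 4 and hydrogenolysis only) and much worse before it.

Alternative 2: The cut removes C4–C4a and O1–C2 of the central unit. The trimer skeleton A3 (central unit a 4-aryl-4H-chromene) would come from phenol A4, which carries the upper unit ortho to its hydroxyl, and enone A5, a chalcone-type ketone on C8 of the lower unit. In the forward step a BINOL-derived chiral phosphoric acid would direct the ortho carbon of A4 to the β-carbon of A5, and hemiketalisation with loss of water would close ring C.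
- In its favour: it is the most convergent of the four plans, because the ring-forming step itself unites an upper and a lower half that could each derive from 2; this is better than the chosen plan, which makes the two interflavan bonds in separate steps. A C4 centre set by C–C bond formation cannot erode by reversal, also a point on which it is better.
- Against it here: the β-carbon carries a 2,6-disubstituted aryl group and the phenol carries a whole flavan, a heavy steric load for a catalyst that must hold both partners, and both partners are chiral. A3 still lacks C2, C3 and the C3 oxygen of the central unit. Hydroboration anti to the C4 aryl group would place H at C2 and OH at C3 on the same face, which is wrong at C2. Correction through the ketone would require hydride delivery syn to the C4 aryl group, a mismatched case.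
- Comparison: on structure it builds the ring with three stereocentres, the chosen plan the ring with two. On mechanism both are organocatalytic phenol annulations, carbon-first there and oxygen-first here. On step economy it needs about six steps after the key step (hydroboration–oxidation, oxidation, epimerisation, reduction, acylation, hydrogenolysis) against four.

Alternative 3: The cut is the C2=C3 bond of the upper unit. The upper–central dimer A6 (upper unit a 4-aryl-4H-chromene, central unit benzylated and galloylated) would come from diene A7, which has an α-aryl vinyl ether on the upper ring A oxygen and a vinyl group on C4. In the forward step the second-generation Grubbs catalyst would close the ring with loss of ethylene.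
- In its favour: the conditions are neutral and tolerate benzyl ethers and the ester. The central unit with its ester comes from the pool, equal to the chosen plan. The ring closure has no regiochemical question, also equal, and it cannot epimerise an oxygen-bearing centre, which is better than the reversible oxa-Michael step of the chosen plan.
- Against it here: a 1,1-disubstituted electron-rich enol ether is a poor partner and, if the catalyst loads there, gives a stabilised Ru=C(OAr)Ar carbene. The C4 vinyl group lies between two ortho,ortho-disubstituted aryl rings, and Ru–H species could move its double bond into conjugation and destroy the doubly benzylic C4 centre. A7 requires that centre to be made selectively beforehand. After A6, C2 and C3 of the upper unit must be relayed from C4 with the same mismatch as in alternative 2. The lower unit must then be attached by oxidation at C4 of the central unit in the presence of the tertiary doubly benzylic C4–H of the upper unit.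
- Comparison: on structure it builds the upper ring C, with three stereocentres, while the chosen plan builds the lower ring C, with two. On mechanism, metathesis creates no stereocentre, whereas the chosen step creates one. On step economy it is longer both before and after the key step.

Key step: step 7

## Route

Step 1
Reactants: 1 (−)-epigallocatechin
Product: 2 5,7,3′,4′,5′-penta-O-benzyl-(−)-epigallocatechin (2R,3R; 3-OH free)
Conditions: BnBr, K2CO3, DMF, 0 °C to rt, Ar
Reagents that add atoms: benzyl bromide, BrCc1ccccc1
Why: Williamson ether synthesis; K2CO3 deprotonates only the five phenols, so the secondary C3 hydroxyl stays free, and cold, air-free conditions limit C2 epimerisation and oxidation of the pyrogallol ring.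

Step 2
Reactants: 2 5,7,3′,4′,5′-penta-O-benzyl-(−)-epigallocatechin
Product: 3 4β-(2-ethoxyethoxy)-5,7,3′,4′,5′-penta-O-benzyl-epigallocatechin (2,3-cis, 3,4-trans)
Conditions: DDQ, 2-ethoxyethanol, CH2Cl2, rt
Reagents that add atoms: 2-ethoxyethanol, CCOCCO
Why: Oxidative benzylic C–H functionalisation; DDQ abstracts hydride from C4 (ortho and para to ring A oxygens) and the cation is trapped by the alcohol anti to the C3 hydroxyl, giving the 4β ether, an established reaction of benzylated flavan-3-ols.

Step 3
Reactants: 3 4β-(2-ethoxyethoxy)-5,7,3′,4′,5′-penta-O-benzyl-epigallocatechin; 4 3,4,5-tris(benzyloxy)benzoic acid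
Product: 5 4β-(2-ethoxyethoxy)-5,7,3′,4′,5′-penta-O-benzyl-epigallocatechin 3-O-[3,4,5-tris(benzyloxy)benzoate]
Conditions: DCC, DMAP (cat.), CH2Cl2, 0 °C to rt
Reagents that add atoms: none
Why: Steglich esterification of the only hydroxyl of 3; the neutral conditions leave the acid-labile C4 ether intact, and acylating now distinguishes the central C3 oxygen from the two that appear later.

Step 4
Reactants: 5 4β-(2-ethoxyethoxy)-5,7,3′,4′,5′-penta-O-benzyl-epigallocatechin 3-O-[3,4,5-tris(benzyloxy)benzoate]; 6 3,5-bis(benzyloxy)phenol
Product: 7 4β-[2-hydroxy-4,6-bis(benzyloxy)phenyl]-octa-O-benzyl-epigallocatechin gallate (2,3-cis, 3,4-trans)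
Conditions: 6 (3 equiv), TMSOTf (0.3 equiv), CH2Cl2, −78 to −40 °C
Reagents that add atoms: none
Why: Lewis acid-mediated Friedel–Crafts alkylation by a flavan-4-yl cation, the reaction type of interflavan bond formation; the C3 acyloxy group can bridge the cation on the α face so the arene enters on the β face (3,4-trans), attack ortho to the hydroxyl of 6 is favoured statistically and sterically (the para carbon lies between two benzyloxy groups), and excess 6 suppresses self-condensation of 5.

Step 5
Reactants: 7 4β-[2-hydroxy-4,6-bis(benzyloxy)phenyl]-octa-O-benzyl-epigallocatechin gallate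
Product: 8 4β-[3-formyl-2-hydroxy-4,6-bis(benzyloxy)phenyl]-octa-O-benzyl-epigallocatechin gallate
Conditions: MgCl2, Et3N, (CH2O)n, MeCN, reflux
Reagents that add atoms: formaldehyde (as paraformaldehyde), C=O
Why: Casnati–Skattebøl ortho-formylation; the phenoxide bound to MgCl+ delivers formaldehyde to its only free ortho carbon and the hydroxymethyl intermediate is oxidised by hydride transfer to a second formaldehyde, while rings without a free hydroxyl, the ester and the stereocentres are unaffected.

Step 6
Reactants: 9 3,4,5-tris(benzyloxy)benzaldehyde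
Product: 10 (E)-3-[3,4,5-tris(benzyloxy)phenyl]prop-2-enal
Conditions: Ph3P=CHCHO (1.1 equiv), toluene, 80 °C
Reagents that add atoms: (triphenylphosphoranylidene)acetaldehyde, O=CC=P(c1ccccc1)(c1ccccc1)c1ccccc1
Why: Wittig olefination with a stabilised ylide gives the E enal; only a small excess of ylide is used to limit a second homologation.

Step 7
Reactants: 8 4β-[3-formyl-2-hydroxy-4,6-bis(benzyloxy)phenyl]-octa-O-benzyl-epigallocatechin gallate; 10 (E)-3-[3,4,5-tris(benzyloxy)phenyl]prop-2-enal
Product: 11 octa-O-benzyl-epigallocatechin gallate joined 4β→8 to (2R)-5,7-bis(benzyloxy)-2-[3,4,5-tris(benzyloxy)phenyl]-2H-chromene-3-carbaldehyde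
Conditions: (S)-α,α-diphenylprolinol trimethylsilyl ether (20 mol %), 2-nitrobenzoic acid (20 mol %), toluene, 4 Å MS, rt
Reagents that add atoms: none
Why: The amine condenses with 10 to an E, s-trans iminium ion whose C(Ph)2OTMS group blocks one face, and the free phenol of 8 adds to the β-carbon from the open face, forming O1–C2 and setting C2 (oxa-Michael). The resulting enamine attacks the neighbouring aryl aldehyde in an intramolecular aldol reaction, a 6-exo-trig closure that forms C3–C4 and ring C of the lower unit, and loss of water with release of the catalyst gives the conjugated 2H-chromene-3-carbaldehyde. The closest known reaction type is the diarylprolinol silyl ether-catalysed domino oxa-Michael/aldol condensation of salicylaldehydes with cinnamaldehydes. With the (S)-catalyst the usual shielding model places the nucleophile on the Si face of the β-carbon, which corresponds to the required (2R) configuration; control comes from the catalyst, because the stereocentres of the central unit are four or more bonds from C2. Regiochemistry is secured by the substrate, since the only free hydroxyl is the one between the interflavan carbon and the formyl group, so only the 4→8 connectivity can form. Chemoselectivity rests on the fact that only 10 can give a conjugated iminium ion, while the hindered, hydrogen-bonded aldehyde of 8 serves only as aldol acceptor and the ester and benzyl ethers are inert. Because the oxa-Michael step is reversible, the reaction should be stopped once 8 is consumed to limit erosion at C2.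

Step 8
Reactants: 11 octa-O-benzyl-epigallocatechin gallate-(4β→8)-(2R)-5,7-bis(benzyloxy)-2-[3,4,5-tris(benzyloxy)phenyl]-2H-chromene-3-carbaldehyde
Product: 13 octa-O-benzyl-epigallocatechin gallate-(4β→8)-(2R)-5,7-bis(benzyloxy)-2-[3,4,5-tris(benzyloxy)phenyl]chroman-3-one, via enol formate 12 (not isolated)
Conditions: mCPBA (1.1 equiv), NaHCO3, CH2Cl2, 0 °C; aq. Na2S2O3 wash; crude 12, KHCO3, MeOH–THF, 0 °C
Reagents that add atoms: 3-chloroperoxybenzoic acid (mCPBA), O=C(OO)c1cccc(Cl)c1
Why: Baeyer–Villiger oxidation of an α-substituted cinnamaldehyde-type enal; the electron-rich alkenyl group migrates in the Criegee adduct to give the enol formate, and mild methanolysis releases the enol, which ketonises by protonation at C4; one equivalent of buffered peracid and a bicarbonate-level base are chosen to spare the electron-rich rings, the ester and the C2 centre next to the new carbonyl.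

Step 9
Reactants: 13 octa-O-benzyl-epigallocatechin gallate-(4β→8)-(2R)-5,7-bis(benzyloxy)-2-[3,4,5-tris(benzyloxy)phenyl]chroman-3-one
Product: 14 octa-O-benzyl-epigallocatechin gallate-(4β→8)-5,7,3′,4′,5′-penta-O-benzyl-epigallocatechin (lower unit 2R,3R with free 3-OH)
Conditions: LiBH(s-Bu)3, THF, −78 °C; aq. NH4Cl
Reagents that add atoms: none
Why: Diastereoselective ketone reduction; the bulky hydride approaches the C3 carbonyl from the face opposite ring B, so the new hydroxyl is cis to the 2-aryl group (2,3-cis), the established outcome for benzylated flavan-3-ones, and at −78 °C the aryl ester is not reduced.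

Step 10
Reactants: 14 octa-O-benzyl-epigallocatechin gallate-(4β→8)-5,7,3′,4′,5′-penta-O-benzyl-epigallocatechin; 3 4β-(2-ethoxyethoxy)-5,7,3′,4′,5′-penta-O-benzyl-epigallocatechin
Product: 15 5,7,3′,4′,5′-penta-O-benzyl-epigallocatechin-(4β→8)-octa-O-benzyl-epigallocatechin gallate-(4β→8)-5,7,3′,4′,5′-penta-O-benzyl-epigallocatechin (free 3-OH on upper and lower units)
Conditions: 3 (1.1 equiv, slow addition), TMSOTf (0.3 equiv), CH2Cl2, −78 °C; aq. NaHCO3
Reagents that add atoms: none
Why: Lewis acid-mediated interflavan bond formation (Friedel–Crafts alkylation by a flavan-4-yl cation); the cation from 3 is attacked by C8 of the central unit of 14, the least hindered free arene carbon (it lies next to the ring oxygen, whereas both C6 sites lie between two benzyloxy groups), anti to the C3 hydroxyl of the electrophile, which sets the new C4 centre as 4β.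

Step 11
Reactants: 15 5,7,3′,4′,5′-penta-O-benzyl-epigallocatechin-(4β→8)-octa-O-benzyl-epigallocatechin gallate-(4β→8)-5,7,3′,4′,5′-penta-O-benzyl-epigallocatechin
Product: 16 epigallocatechin-(4β→8)-epigallocatechin 3-O-gallate-(4β→8)-epigallocatechin (target)
Conditions: H2 (1 atm), Pd(OH)2/C, THF–MeOH–H2O, rt
Reagents that add atoms: none
Why: Catalytic hydrogenolysis removes all eighteen benzyl ethers under neutral conditions; the ester, the two interflavan bonds and the eight stereocentres are not affected.

## Compound list

1 | (−)-epigallocatechin | O[C@@H]1Cc2c(O)cc(O)cc2O[C@@H]1c1cc(O)c(O)c(O)c1 | starting material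
2 | 5,7,3′,4′,5′-penta-O-benzyl-(−)-epigallocatechin | O[C@@H]1Cc2c(OCc5ccccc5)cc(OCc5ccccc5)cc2O[C@@H]1c1cc(OCc5ccccc5)c(OCc5ccccc5)c(OCc5ccccc5)c1 | intermediate
3 | 4β-(2-ethoxyethoxy)-5,7,3′,4′,5′-penta-O-benzyl-epigallocatechin | O[C@@H]1[C@@H](OCCOCC)c2c(OCc5ccccc5)cc(OCc5ccccc5)cc2O[C@@H]1c1cc(OCc5ccccc5)c(OCc5ccccc5)c(OCc5ccccc5)c1 | intermediate
4 | 3,4,5-tris(benzyloxy)benzoic acid | OC(=O)c1cc(OCc2ccccc2)c(OCc2ccccc2)c(OCc2ccccc2)c1 | starting material
5 | 4β-(2-ethoxyethoxy)-5,7,3′,4′,5′-penta-O-benzyl-epigallocatechin 3-O-[3,4,5-tris(benzyloxy)benzoate] | O=C(O[C@@H]1[C@@H](OCCOCC)c2c(OCc5ccccc5)cc(OCc5ccccc5)cc2O[C@@H]1c1cc(OCc5ccccc5)c(OCc5ccccc5)c(OCc5ccccc5)c1)c1cc(OCc5ccccc5)c(OCc5ccccc5)c(OCc5ccccc5)c1 | intermediate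
6 | 3,5-bis(benzyloxy)phenol | Oc1cc(OCc2ccccc2)cc(OCc2ccccc2)c1 | starting material
7 | 4β-[2-hydroxy-4,6-bis(benzyloxy)phenyl]-octa-O-benzyl-epigallocatechin gallate | O=C(O[C@@H]1[C@@H](c2c(OCc5ccccc5)cc(OCc5ccccc5)cc2O)c2c(OCc5ccccc5)cc(OCc5ccccc5)cc2O[C@@H]1c1cc(OCc5ccccc5)c(OCc5ccccc5)c(OCc5ccccc5)c1)c1cc(OCc5ccccc5)c(OCc5ccccc5)c(OCc5ccccc5)c1 | intermediate
8 | 4β-[3-formyl-2-hydroxy-4,6-bis(benzyloxy)phenyl]-octa-O-benzyl-epigallocatechin gallate | O=C(O[C@@H]1[C@@H](c2c(OCc5ccccc5)cc(OCc5ccccc5)c(C=O)c2O)c2c(OCc5ccccc5)cc(OCc5ccccc5)cc2O[C@@H]1c1cc(OCc5ccccc5)c(OCc5ccccc5)c(OCc5ccccc5)c1)c1cc(OCc5ccccc5)c(OCc5ccccc5)c(OCc5ccccc5)c1 | intermediate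
9 | 3,4,5-tris(benzyloxy)benzaldehyde | O=Cc1cc(OCc2ccccc2)c(OCc2ccccc2)c(OCc2ccccc2)c1 | starting material
10 | (E)-3-[3,4,5-tris(benzyloxy)phenyl]prop-2-enal | O=C/C=C/c1cc(OCc2ccccc2)c(OCc2ccccc2)c(OCc2ccccc2)c1 | intermediate
11 | octa-O-benzyl-epigallocatechin gallate-(4β→8)-(2R)-5,7-bis(benzyloxy)-2-[3,4,5-tris(benzyloxy)phenyl]-2H-chromene-3-carbaldehyde | O=C(O[C@@H]1[C@@H](c2c(OCc5ccccc5)cc(OCc5ccccc5)c3c2O[C@H](c2cc(OCc5ccccc5)c(OCc5ccccc5)c(OCc5ccccc5)c2)C(C=O)=C3)c2c(OCc5ccccc5)cc(OCc5ccccc5)cc2O[C@@H]1c1cc(OCc5ccccc5)c(OCc5ccccc5)c(OCc5ccccc5)c1)c1cc(OCc5ccccc5)c(OCc5ccccc5)c(OCc5ccccc5)c1 | intermediate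
12 | enol formate: as 11 with a formyloxy group at C3 of the 2H-chromene in place of the formyl group | O=C(O[C@@H]1[C@@H](c2c(OCc5ccccc5)cc(OCc5ccccc5)c3c2O[C@H](c2cc(OCc5ccccc5)c(OCc5ccccc5)c(OCc5ccccc5)c2)C(OC=O)=C3)c2c(OCc5ccccc5)cc(OCc5ccccc5)cc2O[C@@H]1c1cc(OCc5ccccc5)c(OCc5ccccc5)c(OCc5ccccc5)c1)c1cc(OCc5ccccc5)c(OCc5ccccc5)c(OCc5ccccc5)c1 | intermediate (not isolated)
13 | octa-O-benzyl-epigallocatechin gallate-(4β→8)-(2R)-5,7-bis(benzyloxy)-2-[3,4,5-tris(benzyloxy)phenyl]chroman-3-one | O=C(O[C@@H]1[C@@H](c2c(OCc5ccccc5)cc(OCc5ccccc5)c3c2O[C@H](c2cc(OCc5ccccc5)c(OCc5ccccc5)c(OCc5ccccc5)c2)C(=O)C3)c2c(OCc5ccccc5)cc(OCc5ccccc5)cc2O[C@@H]1c1cc(OCc5ccccc5)c(OCc5ccccc5)c(OCc5ccccc5)c1)c1cc(OCc5ccccc5)c(OCc5ccccc5)c(OCc5ccccc5)c1 | intermediate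
14 | octa-O-benzyl-epigallocatechin gallate-(4β→8)-5,7,3′,4′,5′-penta-O-benzyl-epigallocatechin | O=C(O[C@@H]1[C@@H](c2c(OCc5ccccc5)cc(OCc5ccccc5)c3c2O[C@H](c2cc(OCc5ccccc5)c(OCc5ccccc5)c(OCc5ccccc5)c2)[C@H](O)C3)c2c(OCc5ccccc5)cc(OCc5ccccc5)cc2O[C@@H]1c1cc(OCc5ccccc5)c(OCc5ccccc5)c(OCc5ccccc5)c1)c1cc(OCc5ccccc5)c(OCc5ccccc5)c(OCc5ccccc5)c1 | intermediate
15 | penta-O-benzyl-epigallocatechin-(4β→8)-octa-O-benzyl-epigallocatechin gallate-(4β→8)-penta-O-benzyl-epigallocatechin | O=C(O[C@@H]1[C@@H](c2c(OCc5ccccc5)cc(OCc5ccccc5)c3c2O[C@H](c2cc(OCc5ccccc5)c(OCc5ccccc5)c(OCc5ccccc5)c2)[C@H](O)C3)c2c(OCc5ccccc5)cc(OCc5ccccc5)c([C@H]3c4c(OCc5ccccc5)cc(OCc5ccccc5)cc4O[C@H](c4cc(OCc5ccccc5)c(OCc5ccccc5)c(OCc5ccccc5)c4)[C@@H]3O)c2O[C@@H]1c1cc(OCc5ccccc5)c(OCc5ccccc5)c(OCc5ccccc5)c1)c1cc(OCc5ccccc5)c(OCc5ccccc5)c(OCc5ccccc5)c1 | intermediate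
16 | epigallocatechin-(4β→8)-epigallocatechin 3-O-gallate-(4β→8)-epigallocatechin | O=C(O[C@@H]1[C@@H](c2c(O)cc(O)c3c2O[C@H](c2cc(O)c(O)c(O)c2)[C@H](O)C3)c2c(O)cc(O)c([C@H]3c4c(O)cc(O)cc4O[C@H](c4cc(O)c(O)c(O)c4)[C@@H]3O)c2O[C@@H]1c1cc(O)c(O)c(O)c1)c1cc(O)c(O)c(O)c1 | target

## Step count and least certain steps

Total: 11 steps. Longest linear sequence: 10 steps (1, 2, 3, 4, 5, 7, 8, 9, 10, 11, from 1); step 6 is a one-step branch and 3 is used twice.

**Step 7 (key step).** The most likely failure is slow or incomplete conjugate addition, because the phenol is substituted on both ortho positions and hydrogen-bonded to its formyl group, and the iminium ion of an electron-rich enal is a weak acceptor. A second risk is erosion of the C2 configuration by reversal of the oxa-Michael step, or a mismatch between the catalyst and the chiral central unit. The fallback abandons the de novo construction of the lower unit, which is itself an epigallocatechin. It sets out from 5 and 2: condensation of 5 with an excess of 2 (TMSOTf, CH2Cl2, −78 °C) should join C4 of 5 to C8 of 2 on the β face, by the same reaction type as step 10, and it comes back to the route at 14; no compound outside the list is made (F0).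

**Step 4.** The likely failure is loss of regiocontrol in the Friedel–Crafts step, with attack through the carbon para to the hydroxyl of 6, and competing self-condensation of 5 through its own C8. The fallback sets out from 5 and uses symmetric 2,4,6-trihydroxybenzaldehyde, whose two free ring carbons are equivalent (BF3·OEt2, dioxane–CH2Cl2), to give the single adduct 4β-(3-formyl-2,4,6-trihydroxyphenyl)-octa-O-benzyl-epigallocatechin gallate F1. Benzylation with two equivalents of BnBr and K2CO3 in acetone should etherify the para hydroxyl and the less hindered ortho hydroxyl. The hydroxyl that is chelated to the formyl group and flanked by the flavanyl carbon should remain free, so the sequence comes back at 8 and replaces steps 4 and 5.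

**Step 8.** The likely failures are over-oxidation (epoxidation of the electron-rich enol formate or hydroxylation of a trialkoxyarene ring) and epimerisation at C2 of the ketone during formate cleavage. The fallback sets out from 11 and removes the carbon by rearrangement instead of peracid. Pinnick oxidation (NaClO2, NaH2PO4, 2-methyl-2-butene, t-BuOH–THF–H2O) gives the 2H-chromene-3-carboxylic acid F2. DPPA and Et3N in toluene convert it into the acyl azide F3, which on warming to 80 °C undergoes Curtius rearrangement to the 3-isocyanato-2H-chromene F4. Dilute aqueous HCl in THF hydrolyses this vinyl isocyanate through the enamine to the ketone, and the sequence comes back at 13.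

**Step 10.** The likely failure is insufficient discrimination between nucleophilic sites: self-condensation of 3 through its own C8 and attack at a C6 position of 14, leading to oligomer mixtures. The fallback sets out from 3 and 14 and caps the electrophile. NBS in CH2Cl2 at −20 °C should brominate C8 of 3 to give 8-bromo-4β-(2-ethoxyethoxy)-penta-O-benzyl-epigallocatechin F5, which cannot self-condense and can be used in excess with 14 (TMSOTf, CH2Cl2, −78 °C) to give the 8-bromo protected trimer F6. Hydrogenolysis (H2, Pd(OH)2/C, Et3N, THF–MeOH–H2O) removes the benzyl groups and the bromine together, and the sequence comes back at 16.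

## Further compounds

F0 | step 7 | none | none
F1 | step 4 | 4β-(3-formyl-2,4,6-trihydroxyphenyl)-octa-O-benzyl-epigallocatechin gallate | O=C(O[C@@H]1[C@@H](c2c(O)cc(O)c(C=O)c2O)c2c(OCc5ccccc5)cc(OCc5ccccc5)cc2O[C@@H]1c1cc(OCc5ccccc5)c(OCc5ccccc5)c(OCc5ccccc5)c1)c1cc(OCc5ccccc5)c(OCc5ccccc5)c(OCc5ccccc5)c1
F2 | step 8 | 2H-chromene-3-carboxylic acid corresponding to 11 | O=C(O[C@@H]1[C@@H](c2c(OCc5ccccc5)cc(OCc5ccccc5)c3c2O[C@H](c2cc(OCc5ccccc5)c(OCc5ccccc5)c(OCc5ccccc5)c2)C(C(=O)O)=C3)c2c(OCc5ccccc5)cc(OCc5ccccc5)cc2O[C@@H]1c1cc(OCc5ccccc5)c(OCc5ccccc5)c(OCc5ccccc5)c1)c1cc(OCc5ccccc5)c(OCc5ccccc5)c(OCc5ccccc5)c1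
F3 | step 8 | acyl azide of F2 | O=C(O[C@@H]1[C@@H](c2c(OCc5ccccc5)cc(OCc5ccccc5)c3c2O[C@H](c2cc(OCc5ccccc5)c(OCc5ccccc5)c(OCc5ccccc5)c2)C(C(=O)N=[N+]=[N-])=C3)c2c(OCc5ccccc5)cc(OCc5ccccc5)cc2O[C@@H]1c1cc(OCc5ccccc5)c(OCc5ccccc5)c(OCc5ccccc5)c1)c1cc(OCc5ccccc5)c(OCc5ccccc5)c(OCc5ccccc5)c1
F4 | step 8 | 3-isocyanato-2H-chromene corresponding to 11 | O=C(O[C@@H]1[C@@H](c2c(OCc5ccccc5)cc(OCc5ccccc5)c3c2O[C@H](c2cc(OCc5ccccc5)c(OCc5ccccc5)c(OCc5ccccc5)c2)C(N=C=O)=C3)c2c(OCc5ccccc5)cc(OCc5ccccc5)cc2O[C@@H]1c1cc(OCc5ccccc5)c(OCc5ccccc5)c(OCc5ccccc5)c1)c1cc(OCc5ccccc5)c(OCc5ccccc5)c(OCc5ccccc5)c1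
F5 | step 10 | 8-bromo-4β-(2-ethoxyethoxy)-5,7,3′,4′,5′-penta-O-benzyl-epigallocatechin | O[C@@H]1[C@@H](OCCOCC)c2c(OCc5ccccc5)cc(OCc5ccccc5)c(Br)c2O[C@@H]1c1cc(OCc5ccccc5)c(OCc5ccccc5)c(OCc5ccccc5)c1
F6 | step 10 | protected trimer 15 carrying bromine at C8 of the upper unit | O=C(O[C@@H]1[C@@H](c2c(OCc5ccccc5)cc(OCc5ccccc5)c3c2O[C@H](c2cc(OCc5ccccc5)c(OCc5ccccc5)c(OCc5ccccc5)c2)[C@H](O)C3)c2c(OCc5ccccc5)cc(OCc5ccccc5)c([C@H]3c4c(OCc5ccccc5)cc(OCc5ccccc5)c(Br)c4O[C@H](c4cc(OCc5ccccc5)c(OCc5ccccc5)c(OCc5ccccc5)c4)[C@@H]3O)c2O[C@@H]1c1cc(OCc5ccccc5)c(OCc5ccccc5)c(OCc5ccccc5)c1)c1cc(OCc5ccccc5)c(OCc5ccccc5)c(OCc5ccccc5)c1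
A1 | alternative 1 | benzylated trimer with a free hydroxyl only at C3 of the central unit (3-O-benzyl on upper and lower units) | O[C@@H]1[C@@H](c2c(OCc5ccccc5)cc(OCc5ccccc5)c3c2O[C@H](c2cc(OCc5ccccc5)c(OCc5ccccc5)c(OCc5ccccc5)c2)[C@H](OCc5ccccc5)C3)c2c(OCc5ccccc5)cc(OCc5ccccc5)c([C@H]3c4c(OCc5ccccc5)cc(OCc5ccccc5)cc4O[C@H](c4cc(OCc5ccccc5)c(OCc5ccccc5)c(OCc5ccccc5)c4)[C@@H]3OCc5ccccc5)c2O[C@@H]1c1cc(OCc5ccccc5)c(OCc5ccccc5)c(OCc5ccccc5)c1
A2 | alternative 1 | open-chain bis(aryl ether) with a benzylic carbinol at C4 of the upper unit (drawn as one epimer) and a trans-epoxide at C3–C4 of the central unit | [C@@H]1(c2c(OCc5ccccc5)cc(OCc5ccccc5)c3c2O[C@H](c4cc(OCc5ccccc5)c(OCc5ccccc5)c(OCc5ccccc5)c4)[C@H](OCc5ccccc5)C3)O[C@H]1[C@@H](c4cc(OCc5ccccc5)c(OCc5ccccc5)c(OCc5ccccc5)c4)Oc6c([C@@H](O)[C@@H](OCc5ccccc5)[C@@H](c4cc(OCc5ccccc5)c(OCc5ccccc5)c(OCc5ccccc5)c4)Oc7cc(OCc5ccccc5)cc(OCc5ccccc5)c7)c(OCc5ccccc5)cc(OCc5ccccc5)c6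
A3 | alternative 2 | benzylated trimer skeleton with the central unit as a 4-aryl-4H-chromene | C1=C(c6cc(OCc5ccccc5)c(OCc5ccccc5)c(OCc5ccccc5)c6)Oc2c([C@H]3c4c(OCc5ccccc5)cc(OCc5ccccc5)cc4O[C@H](c4cc(OCc5ccccc5)c(OCc5ccccc5)c(OCc5ccccc5)c4)[C@@H]3OCc5ccccc5)c(OCc5ccccc5)cc(OCc5ccccc5)c2[C@@H]1c2c(OCc5ccccc5)cc(OCc5ccccc5)c3c2O[C@H](c2cc(OCc5ccccc5)c(OCc5ccccc5)c(OCc5ccccc5)c2)[C@H](OCc5ccccc5)C3
A4 | alternative 2 | 3,5-bis(benzyloxy)phenol carrying the hexa-O-benzyl upper unit (through its C4, 4β) at the carbon ortho to the hydroxyl | Oc1cc(OCc5ccccc5)cc(OCc5ccccc5)c1[C@H]3c4c(OCc5ccccc5)cc(OCc5ccccc5)cc4O[C@H](c4cc(OCc5ccccc5)c(OCc5ccccc5)c(OCc5ccccc5)c4)[C@@H]3OCc5ccccc5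
A5 | alternative 2 | (E)-enone: hexa-O-benzyl-epigallocatechin carrying a 3-oxo-3-[3,4,5-tris(benzyloxy)phenyl]prop-1-enyl group at C8 | O=C(/C=C/c2c(OCc5ccccc5)cc(OCc5ccccc5)c3c2O[C@H](c2cc(OCc5ccccc5)c(OCc5ccccc5)c(OCc5ccccc5)c2)[C@H](OCc5ccccc5)C3)c1cc(OCc5ccccc5)c(OCc5ccccc5)c(OCc5ccccc5)c1
A6 | alternative 3 | benzylated upper–central dimer with the upper unit as a 4-aryl-4H-chromene | C1=C(c6cc(OCc5ccccc5)c(OCc5ccccc5)c(OCc5ccccc5)c6)Oc2cc(OCc5ccccc5)cc(OCc5ccccc5)c2[C@@H]1c2c(OCc5ccccc5)cc(OCc5ccccc5)c3c2O[C@H](c2cc(OCc5ccccc5)c(OCc5ccccc5)c(OCc5ccccc5)c2)[C@H](OC(=O)c2cc(OCc5ccccc5)c(OCc5ccccc5)c(OCc5ccccc5)c2)C3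
A7 | alternative 3 | diene: octa-O-benzyl-epigallocatechin gallate carrying at C8 a 1-arylprop-2-enyl group whose aryl ring bears the α-aryl vinyl ether | C=C[C@H](c2c(OCc5ccccc5)cc(OCc5ccccc5)cc2OC(=C)c2cc(OCc5ccccc5)c(OCc5ccccc5)c(OCc5ccccc5)c2)c2c(OCc5ccccc5)cc(OCc5ccccc5)c3c2O[C@H](c2cc(OCc5ccccc5)c(OCc5ccccc5)c(OCc5ccccc5)c2)[C@H](OC(=O)c2cc(OCc5ccccc5)c(OCc5ccccc5)c(OCc5ccccc5)c2)C3
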